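**Conventions.** Atom labels C1–C10 are those of the ring carbons of the target and are kept for the same atoms in every intermediate: C1 (ring-fusion carbon with methyl), C2, C3, C4 (isopropyl carbinol), C5 (ring-fusion CH), C6, C7, C8 (methyl), C9, C10 (bonded to C1). β is the face of the C1 methyl, α the opposite face.

**Assumption.** Commercial (S)-(+)-terpinen-4-ol is used enantiomerically pure (upgraded if needed); C4 is never touched, so the target inherits its enantiomeric purity.

## Analysis of the target

The target (26) is a daucane-type hydroazulene: a cyclopentane (C1–C5) and a cycloheptane (C1, C5–C10) share the C1–C5 bond. It has seven stereocentres (C1, C4, C5, C6, C8, C9, C10), interrupted only by the C2/C3 and C7 methylenes. The ring fusion is trans: the C1 methyl and the C4 hydroxyl are β, while H5 and all three oxygens on the seven-membered ring (C6 ester, C8/C9 epoxide, C10 hydroxyl) are α. The sensitive groups are the angelate (a (Z)-enoate that isomerises to the tiglate under nucleophiles, base or heat), the trisubstituted epoxide next to a free secondary alcohol (Payne rearrangement, acid opening), and the tertiary C4 alcohol β to the C6 oxygen (dehydration; retro-aldol whenever C6 is a ketone). The difficulty is the run of three congested carbons C4–C5–C1 at a trans ring fusion, with quaternary C1 wedged between C5 and the C10 carbinol, plus the dense α-face oxygenation. The strategy rests on one feature: oxygenated C6 with its neighbours C5 and C7 is a three-carbon oxyallyl unit, the other four ring atoms C8, C9, C10, C1 are a diene, and C2–C3–C4 is a tether from the diene terminus C1 to the oxyallyl terminus C5. A linear chain that carries only the C4 stereocentre can therefore be folded into both rings at once, and that stereocentre with both of its arms is available from (S)-terpinen-4-ol (1).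

## Retrosynthetic reasoning

**Epoxide (26 ⇒ 25).** The C8/C9 epoxide is cut first, because it is the most fragile group and because the 10α-hydroxyl of 25 can deliver the oxygen to its own face. The forward reaction has to be a hydroxyl-directed epoxidation that ignores the electron-poor angelate alkene.

**Ester (25 ⇒ 24 ⇒ 21 + 22).** The C6–O acyl bond is cut next. The angelate goes on late because selenium nucleophiles and base isomerise it. C10–OH must be masked at that point (24) so that only the secondary C6 hydroxyl of 21 meets angelic acid (22).

**C6 carbinol (21 ⇒ 20 ⇒ 19 ⇒ 18).** The C6–H bond is cut back to the ketone. The tertiary C4 hydroxyl is β to C6, so an internally delivered hydride gives the 1,3-anti diol, which is the 6α-alcohol. This requires C4–OH free and C10–OH masked (20). The order is therefore desilylation at C4 (18 ⇒ 19) and then selective silylation of the secondary C10 hydroxyl (19 ⇒ 20). This avoids having to remove a tertiary silyl ether in the presence of a secondary one.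

**Allylic alcohol (18 ⇒ 16 ⇒ 15 ⇒ 14).** The 10α-hydroxyl and the C8=C9 alkene are traced back to a C9=C10 alkene by a 1,3-transposition: α-epoxide 15, anti opening at C9 by a selenolate (16), selenoxide syn-elimination. The cycloaddition necessarily leaves its alkene at C9=C10, so this is the price of the key step. It is stereochemically coherent only if H8 is cis to selenium, i.e. the C8 methyl of 14 is α.

**Both rings (14 ⇒ 12).** C1–C5 and C7–C8 are cut together. This removes the five- and seven-membered rings and three stereocentres in one operation and leaves an acyclic chloromethyl ketone with an (E,E)-diene. The forward reaction must ionise the chloro ketone to the C5–C6–C7 oxyallyl cation and add it across the diene termini with trans fusion and the C1 methyl cis to the C4 oxygen.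

**Chloro ketone (12 ⇒ 11 ⇒ 10).** The C6–C7 bond is cut: a chloromethyl carbanion adds to aldehyde 10 and the chlorohydrin is oxidised. This is two steps and raises no regiochemical question, unlike chlorination of a methyl ketone.

**Diene (10 ⇒ 9 ⇒ 6 + 7).** The C9–C10 bond and the C1–methyl bond are cut. A ketone olefination at C1 would give a C1=C10 E/Z mixture, and that geometry is copied into C8 in the key step. The trisubstituted alkene is therefore made by syn-carbometalation of terminal alkyne 6 and stereoretentive coupling with (E)-1-bromopropene (7), which fixes both geometries by mechanism.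

**Chain (6 ⇒ 4 ⇒ 2 ⇒ 1).** The alkyne comes from the methyl ketone of 4 (the old methyl carbon becomes C10). Ozonolysis of the ring alkene of the silyl ether 2 releases the C5–C6 arm as an aldehyde (kept as acetal) and the C3–C2–C1 arm as the methyl ketone. C4 comes unchanged from 1.

## Alternatives that were turned down

**Alternative 1:** Disconnection of C1–CH3 and C5–C6 on a cyclopentanone that still has C4 as a ketone: enone A1 (its exocyclic carbon is C10) and aldehyde A2 (C6–C9 with a (Z)-vinyl iodide).
- Forward key step: Cu(OTf)2 with a chiral phosphoramidite transfers methyl from AlMe3 to C1, and the aluminium enolate adds through C5 to A2, giving the anti aldol A3. No ring closes. The seven-membered ring would follow by Nozaki–Hiyama–Kishi closure of C9 onto a C10 aldehyde, and the C4 carbinol by isopropyl addition.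
- For it: the quaternary C1 centre is set by a catalyst in a well-precedented reaction, which is stronger than the chosen route, where C1 depends on how a chain folds. The later closure gives the C8=C9/C10–OH allylic alcohol directly, so the three-step transposition is not needed.
- Against it: the key step builds no ring. Enolate trapping must tell CH3 from CH2OSi at C1 to put C6 cis to the methyl. The C6 and C10 carbinols each rest on separate, weakly biased additions. The C4 carbinol needs an isopropyl nucleophile to add to a hindered, easily enolised ketone next to C5 in a retro-aldol-prone setting. Rings, C4 and the oxidation states are all handled one at a time, so the route is clearly longer.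
- Comparison: the chosen strategy takes C4 from the chiral pool and closes both rings in one step, at the cost of an unproven diastereoselection.

**Alternative 2:** Disconnection of C7–C8 and C1–C10 between the terpinen-4-ol-derived vinylcyclopentene A4 and the siloxy vinyldiazo ester A5.
- Forward key step: Rh2(S-DOSP)4 (or its enantiomer, whichever matches C4) forms the vinylcarbenoid, which cyclopropanates the vinyl group; Cope rearrangement of the resulting divinylcyclopropane closes the seven-membered ring to A6.
- For it: this is a known reaction class. C1 and C10 are set under reagent control and C10 arrives oxygenated with the right configuration. The C5=C6 alkene can be hydroborated to H5α/6α-OH. On precedent and on control of C1 it is stronger than the chosen route.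
- Against it: C8 arrives as an ester that must be reduced to methyl in two operations. A diazo reagent and a chiral dirhodium catalyst are needed. The five-membered ring must be made first by an aldol condensation next to a β-silyloxy group. The Cope step must form a quaternary centre, and the face of the hydroboration is not secured.
- Comparison: the step count is similar to the chosen route, which instead forms both rings from an acyclic chain without diazo chemistry and delivers the C8 methyl and C6 oxygen at usable oxidation levels. Because it shares 1–3 with the chosen route, this alternative is kept as the fallback for the key step.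

**Alternative 3:** Disconnection of C1–C5 by a pinacol-type 1,2-shift in a Wieland–Miescher-derived cis-decalin A7 (C6 tertiary hydroxyl, C5 mesylate).
- Forward key step: KOt-Bu (or Et2AlCl) generates the C6 alkoxide, C1 migrates from C6 to C5 anti to the leaving mesylate, ring A contracts to five and ring B expands to seven, with C6 as the ketone in A8.
- For it: this is the most reliable key step of the four. The migration is stereospecific, the trans fusion follows from inversion at C5, and quaternary C1 comes from a cheap enantiopure building block.
- Against it: A8 carries three bare methylenes at C7–C9. The C8 methyl, the C8=C9 alkene and the 10α-hydroxyl must all be introduced afterwards by repeated enone chemistry, and hydride approach to a C10 ketone is blocked on the required β face by the C1 methyl. Assembling A7 with the C4 isopropyl carbinol and a defined C5/C6 diol already takes many steps.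
- Comparison: the chosen strategy is far shorter, and its cycloadduct carries ketone, alkene and methyl exactly where the target needs functionality.

Key step: step 8

## Route

Step 1
Reactants: 1 (S)-terpinen-4-ol
Product: 2 (S)-triethyl{[4-methyl-1-(propan-2-yl)cyclohex-3-en-1-yl]oxy}silane
Conditions: TESOTf, 2,6-lutidine, CH2Cl2, 0 °C to rt
Reagents that add atoms: triethylsilyl trifluoromethanesulfonate, CC[Si](CC)(CC)OS(=O)(=O)C(F)(F)F
Why: Silyl triflate/2,6-lutidine silylation of a hindered tertiary alcohol; the ether prevents hemiketal formation and retro-aldol-type cleavage once the carbonyls are unveiled and stays on until step 12.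

Step 2
Reactants: 2 (S)-triethyl{[4-methyl-1-(propan-2-yl)cyclohex-3-en-1-yl]oxy}silane
Product: 4 (S)-7,7-dimethoxy-5-(propan-2-yl)-5-[(triethylsilyl)oxy]heptan-2-one, via keto aldehyde 3 (not isolated)
Conditions: O3, CH2Cl2/MeOH, −78 °C; Me2S, −78 °C to rt; then HC(OMe)3, CeCl3·7H2O (cat.), MeOH, rt
Reagents that add atoms: ozone, [O-][O+]=O; trimethyl orthoformate, COC(OC)OC
Why: Ozonolysis with reductive work-up cleaves the only alkene to the methyl ketone (C1) and the aldehyde (C6), whichever way the primary ozonide fragments; CeCl3-catalysed acetalisation with the orthoformate is selective for the aldehyde, so the two termini are differentiated in one flask. C4 is not involved.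

Step 3
Reactants: 4 (S)-7,7-dimethoxy-5-(propan-2-yl)-5-[(triethylsilyl)oxy]heptan-2-one
Product: 6 (S)-7,7-dimethoxy-5-(propan-2-yl)-5-[(triethylsilyl)oxy]hept-1-yne, via enol phosphate 5 (not isolated)
Conditions: LiN(i-Pr)2, THF, −78 °C; ClP(O)(OEt)2, −78 °C to rt; LiN(i-Pr)2 (2.3 equiv), −78 °C to rt
Reagents that add atoms: none
Why: Kinetic deprotonation at the methyl group, O-phosphorylation and amide-induced elimination of the enol phosphate convert the methyl ketone into the terminal alkyne; the former methyl carbon becomes C10. Acetal and silyl ether are inert to amide base.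

Step 4
Reactants: 6 (S)-7,7-dimethoxy-5-(propan-2-yl)-5-[(triethylsilyl)oxy]hept-1-yne; 7 (E)-1-bromoprop-1-ene
Product: 9 (S,6E,8E)-1,1-dimethoxy-6-methyl-3-(propan-2-yl)-3-[(triethylsilyl)oxy]deca-6,8-diene, via alkenylalane 8 (not isolated)
Conditions: Me3Al, Cp2ZrCl2 (cat.), H2O (1 equiv), CH2Cl2, −25 °C; then 7, Pd(PPh3)4 (cat.), ZnCl2, THF, rt
Reagents that add atoms: trimethylaluminium, C[Al](C)C
Why: Zirconium-catalysed syn-carboalumination (Negishi) puts methyl on C1 and aluminium on C10 on the same side, and the palladium-catalysed coupling of the alkenylalane with 7 (Negishi coupling) retains both alkene geometries, so the (E,E)-diene is fixed by mechanism. The water-accelerated low-temperature variant is chosen to keep the Lewis-acidic aluminium away from the acetal.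

Step 5
Reactants: 9 (S,6E,8E)-1,1-dimethoxy-6-methyl-3-(propan-2-yl)-3-[(triethylsilyl)oxy]deca-6,8-diene
Product: 10 (S,6E,8E)-6-methyl-3-(propan-2-yl)-3-[(triethylsilyl)oxy]deca-6,8-dienal
Conditions: PPTS (cat.), acetone/H2O, 45 °C
Reagents that add atoms: water, O
Why: Mild acid-catalysed acetal hydrolysis; pyridinium tosylate is too weak to cleave the hindered tertiary silyl ether or to protonate the diene.

Step 6
Reactants: 10 (S,6E,8E)-6-methyl-3-(propan-2-yl)-3-[(triethylsilyl)oxy]deca-6,8-dienal
Product: 11 (4S,7E,9E)-1-chloro-7-methyl-4-(propan-2-yl)-4-[(triethylsilyl)oxy]undeca-7,9-dien-2-ol (both C2 epimers)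
Conditions: ICH2Cl, MeLi·LiBr, THF, −78 °C; AcOH, −78 °C
Reagents that add atoms: chloroiodomethane, ClCI
Why: Chloromethyllithium, generated by iodine–lithium exchange in the presence of the aldehyde, adds to the carbonyl (carbenoid 1,2-addition) and brings in C7 with its chlorine; the cold acidic quench prevents closure to the epoxide. The new carbinol centre forms as both epimers and is removed in step 7.

Step 7
Reactants: 11 (4S,7E,9E)-1-chloro-7-methyl-4-(propan-2-yl)-4-[(triethylsilyl)oxy]undeca-7,9-dien-2-ol
Product: 12 (4S,7E,9E)-1-chloro-7-methyl-4-(propan-2-yl)-4-[(triethylsilyl)oxy]undeca-7,9-dien-2-one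
Conditions: Dess–Martin periodinane, NaHCO3, CH2Cl2, 0 °C to rt
Reagents that add atoms: none
Why: Dess–Martin oxidation of the chlorohydrin under buffered, non-basic conditions gives the chloromethyl ketone without touching the diene or eliminating the β-silyloxy group.

Step 8
Reactants: 12 (4S,7E,9E)-1-chloro-7-methyl-4-(propan-2-yl)-4-[(triethylsilyl)oxy]undeca-7,9-dien-2-one
Product: 14 trans-fused hydroazul-9-en-6-one (C1 methyl β; C4 triethylsilyloxy β and isopropyl α; H5 α; C8 methyl α), via oxyallyl cation 13 (not isolated)
Conditions: Et3N, LiClO4, CF3CH2OH (0.01 M), 0 °C to rt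
Reagents that add atoms: none
Why: Proposed new method: Et3N reversibly enolises the ketone toward C5, and in the strongly ionising LiClO4/CF3CH2OH medium this enolate loses chloride from C7 to give the lithium-bound oxyallyl cation 13 (C5–C6–C7), which adds to the tethered diene as a three-carbon cation across a four-carbon diene; the closest known reaction type is the intramolecular (4+3) cycloaddition of oxyallyl cations from α-halo ketones with tethered dienes, and new here are a diene terminus (C1) that becomes quaternary and a β-silyloxy group next to the oxyallyl. Bonding should be asynchronous: unsubstituted C7 attacks the less hindered C8, positive charge develops at tertiary allylic C1, and C5 captures it. The five-membered ring closes by C1–C5 through the C2–C3–C4 tether in a 5-exo-trig sense, with both reacting π bonds (C5=C6 and C1=C10) outside the new ring; the seven-membered ring is completed by C7–C8 across the diene termini, endo with respect to both π systems and suprafacial on both. C8 is set by the diene geometry: suprafacial addition to the s-cis (E,E)-diene puts the two inside groups (C1 methyl and H8) cis, hence the C8 methyl α. C5 is set by C4: the tether only allows the C4 substituent cis to the oxyallyl oxygen, the small lithium-coordinating silyloxy oxygen should lie in the oxyallyl plane, and isopropyl and C3 then sit on opposite faces, so the diene reaches C5 from the C3 face, which places C6 cis to the silyloxy group and H5 cis to isopropyl. C1 is set by the mutual orientation of the two π planes: only the extended arrangement (oxyallyl C–O turned away from C9/C10) puts H5 and the C1 methyl anti and gives the trans fusion with the methyl cis to the C4 oxygen; this is the usual mode of three-atom-tethered, asynchronous cation cycloadditions but it is not secured here, because the inside methyl on C1 lies under the oxyallyl in that arrangement. Ionisation has to be faster than loss of the C4 silyloxy group from the C5 enolate, Favorskii rearrangement and solvent capture, which is why a weak amine base, a non-nucleophilic ionising solvent, lithium assistance and high dilution are used.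

Step 9
Reactants: 14 trans-fused hydroazul-9-en-6-one
Product: 15 9α,10α-epoxide of 14
Conditions: dimethyldioxirane, acetone/CH2Cl2, −20 to 0 °C
Reagents that add atoms: dimethyldioxirane, CC1(C)OO1
Why: Electrophilic epoxidation with a neutral dioxirane, to which ketone and silyl ether are inert. The trans fusion holds the C1 methyl axial on the β face whereas the C8 methyl can turn equatorial, so the oxidant should approach C9=C10 from the α face.

Step 10
Reactants: 15 9α,10α-epoxide of 14
Product: 16 9β-phenylselanyl-10α-hydroxy ketone
Conditions: PhSeSePh, NaBH4, EtOH, rt (pre-formed); then 15, rt to 50 °C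
Reagents that add atoms: diphenyl diselenide, c1ccc(cc1)[Se][Se]c1ccccc1
Why: SN2 opening of the epoxide by the selenolate Na[PhSeB(OEt)3] at C9 (C10 is neopentyl), anti to the oxygen, gives the 9β-selenide and the 10α-alcohol, a diaxial-type opening next to an angular methyl. The reagent is pre-formed so that no hydride is left for the ketone, and H5, flanked by two quaternary carbons, is slow to enolise in this weakly basic medium.

Step 11
Reactants: 16 9β-phenylselanyl-10α-hydroxy ketone
Product: 18 10α-hydroxy-hydroazul-8-en-6-one (C4 triethylsilyloxy), via selenoxide 17 (not isolated)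
Conditions: mCPBA, CH2Cl2, −78 °C; i-Pr2NH, −78 °C to rt
Reagents that add atoms: none
Why: Oxidation to the selenoxide and syn-elimination (selenoxide elimination): the only syn hydrogen not on the carbinol carbon is H8, which is β like selenium because of the C8 configuration set in step 8, so the alkene forms at C8=C9 and C10 keeps its α-hydroxyl (net 1,3-transposition). The amine scavenges the selenenic acid, and the peracid is consumed at low temperature before it can attack the ketone or the new alkene.

Step 12
Reactants: 18 10α-hydroxy-hydroazul-8-en-6-one (C4 triethylsilyloxy)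
Product: 19 4β,10α-dihydroxy-hydroazul-8-en-6-one
Conditions: HF·pyridine, pyridine, THF, 0 °C to rt
Reagents that add atoms: none
Why: Fluoride cleavage of the only silyl ether under buffered acidic conditions, which avoid the retro-aldol that base would provoke in the resulting β-hydroxy ketone.

Step 13
Reactants: 19 4β,10α-dihydroxy-hydroazul-8-en-6-one
Product: 20 10α-(tert-butyldimethylsilyloxy)-4β-hydroxy-hydroazul-8-en-6-one
Conditions: TBSOTf (1.1 equiv), 2,6-lutidine, CH2Cl2, −78 °C
Reagents that add atoms: tert-butyldimethylsilyl trifluoromethanesulfonate, CC(C)(C)[Si](C)(C)OS(=O)(=O)C(F)(F)F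
Why: Low-temperature silyl triflate silylation discriminates the secondary allylic C10 hydroxyl from the tertiary C4 hydroxyl flanked by isopropyl. Masking C10 leaves C4–OH as the only directing group in step 14 and C6–OH as the only acylable hydroxyl in step 15.

Step 14
Reactants: 20 10α-(tert-butyldimethylsilyloxy)-4β-hydroxy-hydroazul-8-en-6-one
Product: 21 10α-(tert-butyldimethylsilyloxy)-hydroazul-8-ene-4β,6α-diol
Conditions: Me4NBH(OAc)3, MeCN/AcOH, −30 to 0 °C
Reagents that add atoms: none
Why: Evans–Saksena reduction: the C4 hydroxyl exchanges onto boron and delivers hydride intramolecularly to the β face of the C6 carbonyl through a six-membered transition state, giving the 1,3-anti diol, i.e. the 6α-alcohol. The cold, weakly acidic medium should not move the β,γ-alkene into conjugation.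

Step 15
Reactants: 21 10α-(tert-butyldimethylsilyloxy)-hydroazul-8-ene-4β,6α-diol; 22 angelic acid
Product: 24 6α-angeloyloxy-10α-(tert-butyldimethylsilyloxy)-hydroazul-8-en-4β-ol, via mixed anhydride 23 (not isolated)
Conditions: 22, 2,4,6-trichlorobenzoyl chloride, Et3N, toluene, rt; then 21, toluene, 80 °C
Reagents that add atoms: none
Why: Yamaguchi-type esterification through the mixed anhydride of angelic acid, run without a nucleophilic catalyst, which is the mode that keeps the (Z)-alkene from isomerising to the tiglate. Only the secondary C6 hydroxyl is free to react (C4 is tertiary, C10 is silylated).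

Step 16
Reactants: 24 6α-angeloyloxy-10α-(tert-butyldimethylsilyloxy)-hydroazul-8-en-4β-ol
Product: 25 6α-angeloyloxy-hydroazul-8-ene-4β,10α-diol
Conditions: HF·pyridine, pyridine, THF, 0 °C to rt
Reagents that add atoms: none
Why: Buffered fluoride desilylation without base, so neither acyl migration nor angelate isomerisation is expected.

Step 17
Reactants: 25 6α-angeloyloxy-hydroazul-8-ene-4β,10α-diol
Product: 26 target
Conditions: VO(acac)2 (cat.), t-BuOOH, CH2Cl2, 0 °C to rt
Reagents that add atoms: tert-butyl hydroperoxide, CC(C)(C)OO
Why: Vanadium-catalysed hydroxyl-directed epoxidation: the C10 hydroxyl binds vanadium and the peroxide oxygen is delivered to the C8=C9 alkene on the same (α) face, giving the cis epoxy alcohol. The electron-poor angelate alkene and the remote tertiary alcohol take no part.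

## Compound list

1 | (S)-terpinen-4-ol [(S)-4-methyl-1-(propan-2-yl)cyclohex-3-en-1-ol] | CC1=CC[C@](O)(C(C)C)CC1 | starting material
2 | (S)-triethyl{[4-methyl-1-(propan-2-yl)cyclohex-3-en-1-yl]oxy}silane | CC1=CC[C@](O[Si](CC)(CC)CC)(C(C)C)CC1 | intermediate
3 | (S)-6-oxo-3-(propan-2-yl)-3-[(triethylsilyl)oxy]heptanal (keto aldehyde, not isolated) | O=CC[C@](O[Si](CC)(CC)CC)(C(C)C)CCC(C)=O | intermediate
4 | (S)-7,7-dimethoxy-5-(propan-2-yl)-5-[(triethylsilyl)oxy]heptan-2-one | COC(OC)C[C@](O[Si](CC)(CC)CC)(C(C)C)CCC(C)=O | intermediate
5 | diethyl (S)-7,7-dimethoxy-5-(propan-2-yl)-5-[(triethylsilyl)oxy]hept-1-en-2-yl phosphate (enol phosphate, not isolated) | COC(OC)C[C@](O[Si](CC)(CC)CC)(C(C)C)CCC(=C)OP(=O)(OCC)OCC | intermediate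
6 | (S)-7,7-dimethoxy-5-(propan-2-yl)-5-[(triethylsilyl)oxy]hept-1-yne | COC(OC)C[C@](O[Si](CC)(CC)CC)(C(C)C)CCC#C | intermediate
7 | (E)-1-bromoprop-1-ene | C/C=C/Br | starting material
8 | (S,E)-{7,7-dimethoxy-2-methyl-5-(propan-2-yl)-5-[(triethylsilyl)oxy]hept-1-en-1-yl}dimethylalane (alkenylalane, not isolated) | COC(OC)C[C@](O[Si](CC)(CC)CC)(C(C)C)CC/C(C)=C/[Al](C)C | intermediate
9 | (S,6E,8E)-1,1-dimethoxy-6-methyl-3-(propan-2-yl)-3-[(triethylsilyl)oxy]deca-6,8-diene | COC(OC)C[C@](O[Si](CC)(CC)CC)(C(C)C)CC/C(C)=C/C=C/C | intermediate
10 | (S,6E,8E)-6-methyl-3-(propan-2-yl)-3-[(triethylsilyl)oxy]deca-6,8-dienal | O=CC[C@](O[Si](CC)(CC)CC)(C(C)C)CC/C(C)=C/C=C/C | intermediate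
11 | (4S,7E,9E)-1-chloro-7-methyl-4-(propan-2-yl)-4-[(triethylsilyl)oxy]undeca-7,9-dien-2-ol (both C2 epimers) | ClCC(O)C[C@](O[Si](CC)(CC)CC)(C(C)C)CC/C(C)=C/C=C/C | intermediate
12 | (4S,7E,9E)-1-chloro-7-methyl-4-(propan-2-yl)-4-[(triethylsilyl)oxy]undeca-7,9-dien-2-one (precursor of the key step) | ClCC(=O)C[C@](O[Si](CC)(CC)CC)(C(C)C)CC/C(C)=C/C=C/C | intermediate
13 | oxyallyl cation from 12 (C5–C6–C7 zwitterion after loss of chloride, C4 unchanged; not isolated) | [CH2+]C([O-])=C[C@](O[Si](CC)(CC)CC)(C(C)C)CC/C(C)=C/C=C/C | intermediate
14 | trans-fused hydroazul-9-en-6-one: C1 methyl β, C4 triethylsilyloxy β and isopropyl α, H5 α, C8 methyl α (product of the key step) | O=C1C[C@@H](C)C=C[C@@]2(C)CC[C@@](O[Si](CC)(CC)CC)(C(C)C)[C@H]12 | intermediate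
15 | 9α,10α-epoxide of 14 | O=C1C[C@@H](C)[C@H]2O[C@H]2[C@@]2(C)CC[C@@](O[Si](CC)(CC)CC)(C(C)C)[C@H]12 | intermediate
16 | 10α-hydroxy-9β-phenylselanyl ketone (8α-methyl, C4 triethylsilyloxy) | O=C1C[C@@H](C)[C@H]([Se]c3ccccc3)[C@@H](O)[C@@]2(C)CC[C@@](O[Si](CC)(CC)CC)(C(C)C)[C@H]12 | intermediate
17 | selenoxide of 16 (not isolated) | O=C1C[C@@H](C)[C@H]([Se](=O)c3ccccc3)[C@@H](O)[C@@]2(C)CC[C@@](O[Si](CC)(CC)CC)(C(C)C)[C@H]12 | intermediate
18 | 10α-hydroxy-hydroazul-8-en-6-one with C8 methyl on the alkene, C4 triethylsilyloxy β | O=C1CC(C)=C[C@@H](O)[C@@]2(C)CC[C@@](O[Si](CC)(CC)CC)(C(C)C)[C@H]12 | intermediate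
19 | 4β,10α-dihydroxy-hydroazul-8-en-6-one | O=C1CC(C)=C[C@@H](O)[C@@]2(C)CC[C@@](O)(C(C)C)[C@H]12 | intermediate
20 | 10α-(tert-butyldimethylsilyloxy)-4β-hydroxy-hydroazul-8-en-6-one | O=C1CC(C)=C[C@@H](O[Si](C)(C)C(C)(C)C)[C@@]2(C)CC[C@@](O)(C(C)C)[C@H]12 | intermediate
21 | 10α-(tert-butyldimethylsilyloxy)-hydroazul-8-ene-4β,6α-diol | O[C@H]1CC(C)=C[C@@H](O[Si](C)(C)C(C)(C)C)[C@@]2(C)CC[C@@](O)(C(C)C)[C@H]12 | intermediate
22 | angelic acid [(Z)-2-methylbut-2-enoic acid] | C/C=C(/C)C(=O)O | starting material
23 | angelic 2,4,6-trichlorobenzoic anhydride (not isolated) | C/C=C(/C)C(=O)OC(=O)c1c(Cl)cc(Cl)cc1Cl | intermediate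
24 | 6α-angeloyloxy-10α-(tert-butyldimethylsilyloxy)-hydroazul-8-en-4β-ol | C/C=C(/C)C(=O)O[C@H]1CC(C)=C[C@@H](O[Si](C)(C)C(C)(C)C)[C@@]2(C)CC[C@@](O)(C(C)C)[C@H]12 | intermediate
25 | 6α-angeloyloxy-hydroazul-8-ene-4β,10α-diol | C/C=C(/C)C(=O)O[C@H]1CC(C)=C[C@@H](O)[C@@]2(C)CC[C@@](O)(C(C)C)[C@H]12 | intermediate
26 | target | C/C=C(/C)C(=O)O[C@H]1C[C@@]2(C)O[C@H]2[C@@H](O)[C@@]2(C)CC[C@@](O)(C(C)C)[C@H]12 | target

## Step count and least certain steps

Total: 17 steps. Longest linear sequence: 17 steps from 1 (7 and 22 are commercial and enter directly).

**Step 8 (key step, proposed new method).** Two things are most likely to go wrong. First, the C5 enolate may expel the C4 silyloxy group, or the chloro ketone may undergo Favorskii rearrangement or solvolysis, before the cation meets the diene. Second, the two π systems may fold through the compact arrangement, which would give the cis-fused 1,8-diepimer. The fallback uses known reactions only and gives up the one-step closure of both rings. It sets out from keto aldehyde 3, obtained by stopping step 2 after the Me2S reduction. Intramolecular aldol condensation (piperidine, AcOH, benzene) joins C5 to C1 and gives the cyclopentenecarbaldehyde F1. Wittig methylenation (Ph3P=CH2, THF) gives the vinylcyclopentene F2 (the same compound as A4). With the diazo ester A5 and Rh2(S-DOSP)4 or Rh2(R-DOSP)4, whichever is matched to C4, tandem cyclopropanation of the vinyl group and Cope rearrangement close the seven-membered ring (C7–C8 and C1–C10) to the cycloheptadiene F3 (the same compound as A6), with C1 and C10 under catalyst control. Hydroboration–oxidation of the C5=C6 alkene from the α face (BH3·THF; NaBO3) gives the trans-fused 6α-alcohol F4. i-Bu2AlH reduces the ester to the allylic diol F5. Reductive removal of the primary allylic hydroxyl (SO3·pyridine, then LiAlH4) leaves the C8 methyl in F6. Angeloylation as in step 15 gives F7, and HF·pyridine removes both silyl groups, so the fallback comes back to the route at 25, one step from the target.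

**Step 9.** The risk is poor facial selectivity: the C8 methyl sits on the α face, and if the oxidant attacks from the β face the derived selenide has no syn hydrogen for the elimination in step 11. The fallback sets out from 14. NBS in aqueous DME forms the bromonium ion on the face the dioxirane preferred, and water opens it at C9 from the other face to give bromohydrin F8. K2CO3 in MeOH then closes F8 to the epoxide of opposite configuration, and the fallback comes back to the route at 15.

**Step 14.** The risk is that hydride delivery from the hindered tertiary C4 hydroxyl is slow, so that undirected reduction from the open α face competes and gives the 6β-alcohol. The fallback sets out from 20. NaBH4 with CeCl3·7H2O in MeOH reduces from the α face to the 6β-alcohol F9. A Mitsunobu reaction (4-nitrobenzoic acid, PPh3, DIAD) inverts C6 to the 6α-ester F10, and methanolysis (K2CO3, MeOH) returns to the route at 21.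

**Step 4.** The risk is attack of the Lewis-acidic aluminium species on the dimethyl acetal (ionisation and methyl transfer) before carboalumination is complete. The fallback sets out from keto acetal 4 and comes back at 9. Horner–Wadsworth–Emmons olefination of the ketone with the lithium anion of diethyl (E)-but-2-enylphosphonate (n-BuLi, THF/DMPU, −78 °C to rt) gives 9 directly, without the alkyne and without aluminium. It is one step shorter but gives a mixture of C1=C10 isomers, which would have to be separated on AgNO3-impregnated silica before step 8.

## Further compounds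

F1 | step 8 | (R)-2-methyl-5-(propan-2-yl)-5-[(triethylsilyl)oxy]cyclopent-1-ene-1-carbaldehyde (C5=C1 enal, C6 formyl) | O=CC1=C(C)CC[C@@]1(O[Si](CC)(CC)CC)C(C)C
F2 | step 8 | 1-ethenyl-2-methylcyclopentene with C4 triethylsilyloxy and isopropyl (C7=C6–C5=C1 diene; identical with A4) | C=CC1=C(C)CC[C@@]1(O[Si](CC)(CC)CC)C(C)C
F3 | step 8 | hydroazula-5,8-diene with C8 methyl ester, 10α-(tert-butyldimethylsilyloxy), C1 methyl β, C4 triethylsilyloxy β (identical with A6) | C1C(C(=O)OC)=C[C@@H](O[Si](C)(C)C(C)(C)C)[C@@]2(C)CC[C@@](O[Si](CC)(CC)CC)(C(C)C)C2=C1
F4 | step 8 | trans-fused 6α-hydroxy-hydroazul-8-ene with C8 methyl ester, 10α-(tert-butyldimethylsilyloxy), C4 triethylsilyloxy | O[C@H]1CC(C(=O)OC)=C[C@@H](O[Si](C)(C)C(C)(C)C)[C@@]2(C)CC[C@@](O[Si](CC)(CC)CC)(C(C)C)[C@H]12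
F5 | step 8 | 6α-hydroxy-8-(hydroxymethyl)-hydroazul-8-ene, 10α-(tert-butyldimethylsilyloxy), C4 triethylsilyloxy | O[C@H]1CC(CO)=C[C@@H](O[Si](C)(C)C(C)(C)C)[C@@]2(C)CC[C@@](O[Si](CC)(CC)CC)(C(C)C)[C@H]12
F6 | step 8 | 6α-hydroxy-8-methyl-hydroazul-8-ene, 10α-(tert-butyldimethylsilyloxy), C4 triethylsilyloxy | O[C@H]1CC(C)=C[C@@H](O[Si](C)(C)C(C)(C)C)[C@@]2(C)CC[C@@](O[Si](CC)(CC)CC)(C(C)C)[C@H]12
F7 | step 8 | 6α-angeloyloxy-8-methyl-hydroazul-8-ene, 10α-(tert-butyldimethylsilyloxy), C4 triethylsilyloxy | C/C=C(/C)C(=O)O[C@H]1CC(C)=C[C@@H](O[Si](C)(C)C(C)(C)C)[C@@]2(C)CC[C@@](O[Si](CC)(CC)CC)(C(C)C)[C@H]12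
F8 | step 9 | 10β-bromo-9α-hydroxy ketone (8α-methyl, C4 triethylsilyloxy) | O=C1C[C@@H](C)[C@@H](O)[C@H](Br)[C@@]2(C)CC[C@@](O[Si](CC)(CC)CC)(C(C)C)[C@H]12
F9 | step 14 | 10α-(tert-butyldimethylsilyloxy)-hydroazul-8-ene-4β,6β-diol | O[C@@H]1CC(C)=C[C@@H](O[Si](C)(C)C(C)(C)C)[C@@]2(C)CC[C@@](O)(C(C)C)[C@H]12
F10 | step 14 | 6α-(4-nitrobenzoyloxy)-10α-(tert-butyldimethylsilyloxy)-hydroazul-8-en-4β-ol | O=C(O[C@H]1CC(C)=C[C@@H](O[Si](C)(C)C(C)(C)C)[C@@]2(C)CC[C@@](O)(C(C)C)[C@H]12)c1ccc(cc1)[N+](=O)[O-]
F0 | step 4 | none | none
A1 | alternative 1 | 3-{[(tert-butyldimethylsilyl)oxy]methyl}cyclopent-2-en-1-one | O=C1C=C(CO[Si](C)(C)C(C)(C)C)CC1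
A2 | alternative 1 | (Z)-4-iodo-3-methylbut-3-enal | O=CC/C(C)=C\I
A3 | alternative 1 | anti aldol: cyclopentanone with quaternary C1 (methyl, silyloxymethyl) and C5 side chain carrying the C6 carbinol and the (Z)-vinyl iodide | O[C@@H](C/C(C)=C\I)[C@H]1C(=O)CC[C@]1(C)CO[Si](C)(C)C(C)(C)C
A4 | alternative 2 | 1-ethenyl-2-methylcyclopentene with C4 triethylsilyloxy and isopropyl | C=CC1=C(C)CC[C@@]1(O[Si](CC)(CC)CC)C(C)C
A5 | alternative 2 | methyl (E)-4-[(tert-butyldimethylsilyl)oxy]-2-diazobut-3-enoate | COC(=O)C(=[N+]=[N-])/C=C/O[Si](C)(C)C(C)(C)C
A6 | alternative 2 | hydroazula-5,8-diene with quaternary C1, 10α-silyl ether and C8 methyl ester | C1C(C(=O)OC)=C[C@@H](O[Si](C)(C)C(C)(C)C)[C@@]2(C)CC[C@@](O[Si](CC)(CC)CC)(C(C)C)C2=C1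
A7 | alternative 3 | cis-decalin with C1 methyl, C6 tertiary hydroxyl, C5 mesylate, C4 isopropyl carbinol and C10 dioxolane | C[C@]12CC[C@@](O)(C(C)C)[C@H](OS(C)(=O)=O)[C@@]1(O)CCCC23OCCO3
A8 | alternative 3 | trans-fused hydroazulen-6-one with C4 carbinol and C10 dioxolane | O=C1CCCC2(OCCO2)[C@@]2(C)CC[C@@](O)(C(C)C)[C@H]12
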